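**Plan**
- Retrosynthesis: the acid is traced back to its methyl ester; ring A (the salicylate ring) is then cut at C3–C4 and C1–C6 into a four-carbon acetoacetate bis(silyl enol ether) and a three-carbon β-keto acetal that already carries the chain; the keto acetal is cut at the ketone carbon–chain bond into a Weinreb amide and a 10-phenyldecyl Grignard reagent; the Ph–CH2 bond is cut last, to phenylmagnesium bromide and 1,10-dibromodecane.
- Enabling feature: in ring A, C1(CO2H)–C2(OH)–C3 is an acetoacetate unit and C4–C5–C6(alkyl) is a 3-oxoaldehyde unit (C4 at aldehyde level, C6 at ketone level), so the oxygenation alternates around the ring as in a polyketide.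
- Forward order: the chain is joined first (aryl–alkyl coupling, then ketone synthesis); ring A, the only ring made, is closed last around the chain ketone in one benzannulation; the ester is then hydrolysed. Ring B (the phenyl group) is bought.
- Stereochemistry: the target has no stereocentre and no stereogenic double bond; only the regiochemistry of the annulation has to be controlled.

Key step: step 6

Assumption: the double-bond geometry of 10 and 11 is immaterial because these carbons end up in the aromatic ring, so both are drawn without E/Z descriptors; the stereocentres of 7, 12 and 13 are transient and uncontrolled.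

**Step 1**
Reactants: 1 phenylmagnesium bromide; 2 1,10-dibromodecane
Product: 3 (10-bromodecyl)benzene
Conditions: Li2CuCl4 (3 mol %), THF/NMP, 0 → 20 °C; 2 in threefold excess
Reagents that add atoms: none
Why: Copper-catalysed cross-coupling of an aryl Grignard reagent with a primary alkyl bromide (Kumada-type coupling through an organocuprate); the excess of the symmetrical dibromide should keep double arylation low, and unreacted 2 is recovered by distillation.

**Step 2**
Reactants: 4 methyl 3,3-dimethoxypropanoate
Product: 5 N,3,3-trimethoxy-N-methylpropanamide
Conditions: MeNH(OMe)·HCl, i-PrMgCl, THF, −20 → 0 °C; sat. aq. NH4Cl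
Reagents that add atoms: N,O-dimethylhydroxylamine hydrochloride, CNOC.Cl
Why: Direct aminolysis of the ester by the chloromagnesium amide of N,O-dimethylhydroxylamine (Weinreb amide formation); this weakly basic, non-Lewis-acidic nucleophile should leave the dimethyl acetal untouched.

**Step 3**
Reactants: 3 (10-bromodecyl)benzene; 5 N,3,3-trimethoxy-N-methylpropanamide
Product: 8 1,1-dimethoxy-13-phenyltridecan-3-one, via (10-phenyldecyl)magnesium bromide 6 (not isolated), via bromomagnesium hemiaminal chelate 7 (not isolated)
Conditions: 3, Mg, I2 (cat.), THF, 40 °C; then 5, THF, 0 °C; sat. aq. NH4Cl, 0 °C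
Reagents that add atoms: none
Why: Grignard formation from the primary bromide followed by Weinreb ketone synthesis; the five-membered N,O-chelate 7 holds the tetrahedral adduct until the quench, so no tertiary alcohol should form, and the acetal is inert to the organomagnesium reagent.

**Step 4**
Reactants: 9 methyl acetoacetate
Product: 10 methyl 3-(trimethylsilyloxy)but-2-enoate
Conditions: TMSCl, Et3N, hexane, 20 °C
Reagents that add atoms: chlorotrimethylsilane, C[Si](C)(C)Cl
Why: O-silylation of the enol form of the β-keto ester (silyl enol ether formation), favoured by the conjugated enol.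

**Step 5**
Reactants: 10 methyl 3-(trimethylsilyloxy)but-2-enoate
Product: 11 1-methoxy-1,3-bis(trimethylsilyloxy)buta-1,3-diene
Conditions: LiN(i-Pr)2, THF, −78 °C; TMSCl, −78 → 20 °C; filtered under argon and used at once
Reagents that add atoms: chlorotrimethylsilane, C[Si](C)(C)Cl
Why: γ-Deprotonation of the silyloxy crotonate gives the cross-conjugated dienolate, which is silylated at the ester oxygen (kinetic O-silylation of an ester enolate) to the 1,3-bis(silyloxy)diene.

**Step 6**
Reactants: 11 1-methoxy-1,3-bis(trimethylsilyloxy)buta-1,3-diene; 8 1,1-dimethoxy-13-phenyltridecan-3-one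
Product: 14 methyl 2-hydroxy-6-(10-phenyldecyl)benzoate, via open-chain methoxy diketo ester 12 (not isolated), via cyclic aldol 13 (not isolated)
Conditions: 11 (1.5 equiv), TiCl4 (1.1 equiv), CH2Cl2, −78 → 20 °C; then 1 M aq. HCl
Reagents that add atoms: none
Why: TiCl4 ionises the dimethyl acetal of 8 to a methoxycarbenium ion, and the terminal carbon C4 of diene 11 adds to it in a vinylogous Mukaiyama aldol-type reaction, forming the ring A bond C3–C4 and giving the open-chain adduct 12 as its titanium enolate. The carbon between the two carbonyl groups of that enolate then attacks the titanium-activated chain ketone in an intramolecular aldol addition, which forms the C1–C6 bond and closes ring A as cyclohexanone 13 in a 6-(enolexo)-exo-trig closure. β-Elimination of methanol, dehydration of the tertiary alcohol and enolisation of the resulting cyclohexadienone should deliver the aromatic, hydrogen-bonded salicylate 14 on warming and acidic work-up. The closest known reaction type is the Lewis acid-mediated formal [3+3] cyclocondensation of 1,3-bis(silyloxy)-1,3-dienes with β-keto acetals to 6-alkylsalicylates, applied here to a longer alkyl group. No stereocentre remains, because the centres created in 12 and 13 are erased on aromatisation. The selectivity needed is regiochemical: under TiCl4 the acetal is the more electrophilic site of 8 and C4 is the more nucleophilic site of 11, so these pair first and the ketone is left for ring closure beside the ester, which puts the chain at C6 and not at C4.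

**Step 7**
Reactants: 14 methyl 2-hydroxy-6-(10-phenyldecyl)benzoate
Product: 15 2-hydroxy-6-(10-phenyldecyl)benzoic acid
Conditions: NaOH (10 equiv), DMSO/H2O, 80 °C; then 1 M aq. HCl, 0 °C
Reagents that add atoms: sodium hydroxide, [Na+].[OH-]
Why: Saponification by acyl–oxygen cleavage; poorly solvated hydroxide in DMSO should overcome the shielding by the two ortho substituents, and acidification in the cold avoids decarboxylation of the salicylic acid.

**Compound list**
1 | phenylmagnesium bromide | Br[Mg]c1ccccc1 | starting material
2 | 1,10-dibromodecane | BrCCCCCCCCCCBr | starting material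
3 | (10-bromodecyl)benzene | BrCCCCCCCCCCc1ccccc1 | intermediate
4 | methyl 3,3-dimethoxypropanoate | COC(=O)CC(OC)OC | starting material
5 | N,3,3-trimethoxy-N-methylpropanamide | CON(C)C(=O)CC(OC)OC | intermediate
6 | (10-phenyldecyl)magnesium bromide | Br[Mg]CCCCCCCCCCc1ccccc1 | intermediate (not isolated)
7 | bromomagnesium 1,1-dimethoxy-3-[methoxy(methyl)amino]-13-phenyltridecan-3-olate (chelated tetrahedral adduct, racemic) | CON(C)C(O[Mg]Br)(CC(OC)OC)CCCCCCCCCCc1ccccc1 | intermediate (not isolated)
8 | 1,1-dimethoxy-13-phenyltridecan-3-one | COC(OC)CC(=O)CCCCCCCCCCc1ccccc1 | intermediate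
9 | methyl acetoacetate | COC(=O)CC(C)=O | starting material
10 | methyl 3-(trimethylsilyloxy)but-2-enoate | COC(=O)C=C(C)O[Si](C)(C)C | intermediate
11 | 1-methoxy-1,3-bis(trimethylsilyloxy)buta-1,3-diene | COC(O[Si](C)(C)C)=CC(=C)O[Si](C)(C)C | intermediate
12 | methyl 5-methoxy-3,7-dioxo-17-phenylheptadecanoate (racemic, present as its titanium enolate) | COC(=O)CC(=O)CC(OC)CC(=O)CCCCCCCCCCc1ccccc1 | intermediate (not isolated)
13 | methyl 2-hydroxy-4-methoxy-6-oxo-2-(10-phenyldecyl)cyclohexane-1-carboxylate (mixture of diastereomers) | COC(=O)C1C(=O)CC(OC)CC1(O)CCCCCCCCCCc1ccccc1 | intermediate (not isolated)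
14 | methyl 2-hydroxy-6-(10-phenyldecyl)benzoate | COC(=O)c1c(O)cccc1CCCCCCCCCCc1ccccc1 | intermediate
15 | 2-hydroxy-6-(10-phenyldecyl)benzoic acid | O=C(O)c1c(O)cccc1CCCCCCCCCCc1ccccc1 | target

**Step count**
Total: 7 steps. Longest linear sequence: 4 steps (steps 1, 3, 6, 7; the branches through steps 2 and 4–5 are equally long).

**Steps most likely to fail**

Step 6. With the long lipophilic ketone, the pairing of the two nucleophilic and two electrophilic carbons may be less clean than planned. The keto acetal may lose methanol before C–C bond formation, the diene may attack the ketone first (leading towards the 4-alkyl isomer), or the cyclic aldol may stall before aromatisation. The fallback sets out from 8 and 9 and comes back at 14. It makes the same two ring A bonds by enolate chemistry at a lower oxidation level and then dehydrogenates. Reduction of 8 with NaBH4 in MeOH should give 1,1-dimethoxy-13-phenyltridecan-3-ol F1. Aqueous acid (p-TsOH, acetone/H2O) should hydrolyse the acetal and dehydrate the aldol to (E)-13-phenyltridec-2-enal F2. Michael addition of methyl acetoacetate 9 (NaOMe, MeOH) at the β-carbon of the enal forms C1–C6, and intramolecular aldol condensation of the acetyl methyl group with the aldehyde forms C3–C4; this should give methyl 2-oxo-6-(10-phenyldecyl)cyclohex-3-ene-1-carboxylate F3. Bromination–dehydrobromination with CuBr2 and LiBr in refluxing MeCN should then aromatise it to 14.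

Step 3. The Grignard reagent may deprotonate amide 5 at C2 and trigger E1cB loss of methoxide from the acetal carbon, which consumes the nucleophile and destroys the masked aldehyde. The fallback sets out from 3 (as its Grignard reagent 6) and comes back at 8. It installs the acetal carbon last, so that no base-sensitive acetal is exposed to the organometallic. Addition of 6 to N-methoxy-N-methylacetamide should give 12-phenyldodecan-2-one F4. Kinetic deprotonation at the methyl group (LiN(i-Pr)2, THF, −78 °C) and trapping with TMSCl should give trimethyl[(12-phenyldodec-1-en-2-yl)oxy]silane F5. Mukaiyama-type addition of this enol silane to trimethyl orthoformate (TMSOTf cat., CH2Cl2, −78 °C) should then give 8.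

Step 7. Attack of hydroxide at the ester carbonyl is slowed by the two ortho substituents and by the phenoxide that forms first, so the hydrolysis may stall; forcing it by heat risks decarboxylation once the acid is set free. The fallback sets out from 14 and comes back at 15. It cleaves the other ester bond: lithium propane-1-thiolate (LiSPr) in HMPA at 25 °C should attack the ester methyl group in an SN2 dealkylation and give the lithium carboxylate, and cold acidification gives 15. No new isolated compound arises.

**Further compounds**
F1 | step 6 | 1,1-dimethoxy-13-phenyltridecan-3-ol (racemic) | COC(OC)CC(O)CCCCCCCCCCc1ccccc1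
F2 | step 6 | (E)-13-phenyltridec-2-enal | O=C/C=C/CCCCCCCCCCc1ccccc1
F3 | step 6 | methyl 2-oxo-6-(10-phenyldecyl)cyclohex-3-ene-1-carboxylate (racemic, mixture of diastereomers) | COC(=O)C1C(=O)C=CCC1CCCCCCCCCCc1ccccc1
F4 | step 3 | 12-phenyldodecan-2-one | CC(=O)CCCCCCCCCCc1ccccc1
F5 | step 3 | trimethyl[(12-phenyldodec-1-en-2-yl)oxy]silane | C=C(O[Si](C)(C)C)CCCCCCCCCCc1ccccc1
F0 | step 7 | none | none
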